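**Plan**

- Locants: C1 quaternary carbinol, C2 ketone, C3 CH2, C4 CHOH, C5 CHOBz, C6 CHOH (ring), C7 the CH2OBz carbon. C1 and C6 are adjacent oxygen-bearing stereocentres joined by a ring bond, so one suprafacial [3,3] shift can make the C1–C6 bond and set both centres.
- Retrosynthesis: cut C1–C6 first (Ireland–Claisen rearrangement of a δ-lactone enolate; lactone carbonyl C7, ring oxygen on C4, Z-2-silylvinyl C5=C6 on C4), then the lactone C7–O bond, then C1–C2 (glycolate aldol), then C4–C5 (acetylide acylation).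
- Forward: the chain C2–C6 is built and C4 set; the aldol adds C1/C7; the δ-lactone is closed (the only ring before the key step); the rearrangement then turns the lactone into the cyclohexene; oxygenation of C4, C5, C6 and adjustment of C7 and C2 follow.
- Stereochemistry: C4 from Noyori transfer hydrogenation; C2 (spectator, later the ketone) from the Evans auxiliary; C1 and C6 by chirality transfer from C4 and the Z-alkene through an enforced boat; C4/C5 diol by OsO4 anti to silicon; C6–OH by Fleming–Tamao oxidation with retention.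
- Protecting groups: benzyl on C1–O and C2–O (removed together before C2 is oxidised), TBS on C4–O and C6–O (removed last under acidic fluoride).

Key step: step 11

Remark: carbocycles 20–31 are named with the plan locants C1–C7 (not lowest-locant numbering); stereodescriptors refer to these atoms.

**Route**

Step 1
Reactants: 1 ethyl 3,3-diethoxypropanoate
Product: 2 Weinreb amide 3,3-diethoxy-N-methoxy-N-methylpropanamide
Conditions: MeNH(OMe)·HCl, iPrMgCl, THF, −20 → 0 °C
Reagents that add atoms: N,O-dimethylhydroxylamine hydrochloride, CNOC.Cl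
Why: The chloromagnesium amide formed in the flask converts the unhindered ethyl ester directly into the Weinreb amide (ester aminolysis), and the basic medium leaves the diethyl acetal intact.

Step 2
Reactants: 2 3,3-diethoxy-N-methoxy-N-methylpropanamide; 3 ethynyl(dimethyl)phenylsilane
Product: 5 ynone 5,5-diethoxy-1-[dimethyl(phenyl)silyl]pent-1-yn-3-one, via lithium acetylide 4 (not isolated)
Conditions: n-BuLi, THF, −78 °C; then 2, −78 → −20 °C; inverse quench into cold aq. NH4Cl
Reagents that add atoms: none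
Why: Addition of the lithium acetylide to the Weinreb amide gives a chelated tetrahedral adduct that collapses to the ketone only on quench (Weinreb ketone synthesis), so the C4–C5 bond forms without over-addition.

Step 3
Reactants: 5 5,5-diethoxy-1-[dimethyl(phenyl)silyl]pent-1-yn-3-one
Product: 6 alcohol (3R)-5,5-diethoxy-1-[dimethyl(phenyl)silyl]pent-1-yn-3-ol
Conditions: Ru[(R,R)-TsNCH(Ph)CH(Ph)NH](η6-p-cymene) (1 mol%), iPrOH, rt
Reagents that add atoms: none
Why: Noyori asymmetric transfer hydrogenation reduces alkynyl ketones under neutral conditions without touching the triple bond or the acetal, and the (R,R) ligand delivers hydride to the carbonyl face that gives the (R)-carbinol at C4, as for simple alkyl alkynyl ketones.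

Step 4
Reactants: 6 (3R)-5,5-diethoxy-1-[dimethyl(phenyl)silyl]pent-1-yn-3-ol
Product: 7 silyl ether tert-butyl{[(3R)-5,5-diethoxy-1-(dimethylphenylsilyl)pent-1-yn-3-yl]oxy}dimethylsilane
Conditions: TBSCl, imidazole, DMF, rt
Reagents that add atoms: tert-butyldimethylsilyl chloride, CC(C)(C)[Si](C)(C)Cl
Why: Imidazole-mediated silylation of the secondary propargylic alcohol (silyl ether formation) masks the C4 hydroxyl for the aldol and does not disturb the acetal.

Step 5
Reactants: 7 tert-butyl{[(3R)-5,5-diethoxy-1-(dimethylphenylsilyl)pent-1-yn-3-yl]oxy}dimethylsilane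
Product: 8 aldehyde (3R)-3-(tert-butyldimethylsilyloxy)-5-[dimethyl(phenyl)silyl]pent-4-ynal
Conditions: 10% aq. oxalic acid on SiO2, CH2Cl2, rt; used crude
Reagents that add atoms: water, O
Why: Mild acid-catalysed acetal hydrolysis on wet silica releases the C2 aldehyde while the secondary propargylic TBS ether and the alkynylsilane are stable to oxalic acid, and immediate use limits β-elimination of the silyloxy group.

Step 6
Reactants: 9 (4R)-4-benzyl-1,3-oxazolidin-2-one; 10 (benzyloxy)acetyl chloride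
Product: 12 imide (4R)-4-benzyl-3-[(benzyloxy)acetyl]-1,3-oxazolidin-2-one, via lithiated oxazolidinone 11 (not isolated)
Conditions: n-BuLi, THF, −78 °C; then 10, −78 → 0 °C
Reagents that add atoms: none
Why: N-Acylation of the lithiated oxazolidinone by the acid chloride is the standard preparation of glycolate imides for Evans aldol reactions.

Step 7
Reactants: 12 (4R)-4-benzyl-3-[(benzyloxy)acetyl]-1,3-oxazolidin-2-one; 8 (3R)-3-(tert-butyldimethylsilyloxy)-5-[dimethyl(phenyl)silyl]pent-4-ynal
Product: 14 aldol adduct (4R)-4-benzyl-3-[(2R,3S,5R)-2-(benzyloxy)-5-(tert-butyldimethylsilyloxy)-7-(dimethylphenylsilyl)-3-hydroxyhept-6-ynoyl]-1,3-oxazolidin-2-one, via boron enolate 13 (not isolated)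
Conditions: Bu2BOTf, Et3N, CH2Cl2, −78 → 0 °C; then 8, −78 → 0 °C; pH 7 buffer, MeOH, H2O2, 0 °C
Reagents that add atoms: none
Why: The Z-boron enolate adds to the aldehyde through a closed chair transition state (Evans syn aldol) in which the (R)-benzyl auxiliary fixes the enolate face, so the C1–C2 bond forms with C1 as R and C2 as S largely independently of the remote C4 centre.

Step 8
Reactants: 14 aldol adduct
Product: 16 hydroxy lactone (3R,4S,6R)-3-(benzyloxy)-6-[(dimethylphenylsilyl)ethynyl]-4-hydroxyoxan-2-one, via dihydroxy imide 15 (not isolated)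
Conditions: HF·pyridine, pyridine, THF, 0 °C → rt
Reagents that add atoms: none
Why: Buffered HF cleaves the O–Si bond at C4 but not the C(sp)–Si bond, and the freed hydroxyl attacks the activated imide carbonyl in a six-membered acyl transfer (lactonisation with release of the auxiliary), closing the δ-lactone C7–O–C4.

Step 9
Reactants: 16 hydroxy lactone
Product: 17 lactone (3R,4S,6R)-3,4-bis(benzyloxy)-6-[(dimethylphenylsilyl)ethynyl]oxan-2-one
Conditions: BnOC(=NH)CCl3, TfOH (cat.), CH2Cl2/cyclohexane, 0 °C → rt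
Reagents that add atoms: benzyl 2,2,2-trichloroacetimidate, ClC(Cl)(Cl)C(=N)OCc1ccccc1
Why: Acid-catalysed O-benzylation with the trichloroacetimidate avoids the basic conditions under which a β-hydroxy lactone would eliminate or undergo retro-aldol cleavage, and no stereocentre is touched.

Step 10
Reactants: 17 alkynyl lactone
Product: 18 lactone (3R,4S,6R)-3,4-bis(benzyloxy)-6-[(Z)-2-(dimethylphenylsilyl)ethenyl]oxan-2-one
Conditions: H2 (1 atm), Pd/CaCO3 poisoned with Pb(OAc)2, quinoline, EtOAc, rt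
Reagents that add atoms: none
Why: Lindlar semihydrogenation adds hydrogen syn to the silylalkyne and stops at the (Z)-vinylsilane without hydrogenolysis of the benzyl ethers.

Step 11
Reactants: 18 (Z)-vinylsilane lactone
Product: 21 acid (1S,2S,6S)-1,2-bis(benzyloxy)-6-[dimethyl(phenyl)silyl]cyclohex-4-ene-1-carboxylic acid, via silyl ketene acetal 19 (not isolated), via trimethylsilyl ester 20 (not isolated)
Conditions: LiN(iPr)2, TMSCl, Et3N, THF, −100 → −78 °C (lactone added last), then rt; PhMe, 105 °C; aq. citric acid work-up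
Reagents that add atoms: none
Why: LiN(iPr)2 removes the C1 proton in the presence of TMSCl, so the lactone enolate is O-silylated at once to ketene acetal 19, which on heating undergoes a concerted suprafacial [3,3]-sigmatropic shift (Ireland–Claisen rearrangement) that forms C1–C6, breaks O–C4 and moves the alkene to C4=C5, giving silyl ester 20 and, after hydrolysis, acid 21. The closest known reaction type is the Ireland–Claisen rearrangement of silyl ketene acetals of lactones that carry an alkenyl group on the carbinol carbon, which gives cycloalkene carboxylic acids, and α-alkoxy enolates and vinylsilane termini are both established in ester-enolate Claisen chemistry. The cyclohexene closes through the pericyclic C1–C6 bond formation itself: the six-membered lactone holds the O–C7=C1 and C4–C5=C6 units face to face, so only a boat (bicyclo[2.2.2]octane-like) transition state with the C7–O bridge spanning C1 and C4 is possible. C1 is set because the C4 stereocentre places the vinyl group on one face of the ring and C6 can bond only to that face of C1, and C6 is set by the Z geometry, which puts silicon on the inside of the allyl unit and hence cis to the C1 benzyloxy group in the product. The step needs complete transfer of the C4 configuration and no loss of the C2 benzyloxy group by β-elimination; the first is enforced by the ring, the second by in situ silylation at low temperature, and the C2 benzyloxy group, trans to the vinyl group, points away from the incoming silyl terminus.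

Step 12
Reactants: 21 acid
Product: 22 alcohol [(1R,2S,6S)-1,2-bis(benzyloxy)-6-(dimethylphenylsilyl)cyclohex-4-en-1-yl]methanol
Conditions: LiAlH4, THF, 0 °C → reflux
Reagents that add atoms: none
Why: LiAlH4 reduces the hindered carboxylic acid to the primary C7 alcohol (hydride reduction) and leaves the allylsilane and the benzyl ethers intact.

Step 13
Reactants: 22 alcohol
Product: 23 benzoate [(1R,2S,6S)-1,2-bis(benzyloxy)-6-(dimethylphenylsilyl)cyclohex-4-en-1-yl]methyl benzoate
Conditions: BzCl, pyridine, DMAP (cat.), CH2Cl2, 0 °C → rt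
Reagents that add atoms: benzoyl chloride, O=C(Cl)c1ccccc1
Why: DMAP-catalysed acylation of the only free hydroxyl installs the C7 benzoate (esterification).

Step 14
Reactants: 23 benzoate
Product: 24 diol [(1R,2S,4R,5R,6S)-1,2-bis(benzyloxy)-6-(dimethylphenylsilyl)-4,5-dihydroxycyclohexyl]methyl benzoate
Conditions: OsO4 (cat.), NMO, acetone/H2O, rt
Reagents that add atoms: osmium tetroxide (oxygen carrier), O=[Os](=O)(=O)=O; N-methylmorpholine N-oxide, C[N+]1([O-])CCOCC1; water, O
Why: Catalytic OsO4 dihydroxylation (Upjohn conditions) adds both oxygens suprafacially to C4=C5 on the face anti to the bulky, electron-releasing allylic silyl group at C6, giving the cis C4/C5 diol trans to silicon.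

Step 15
Reactants: 24 diol
Product: 25 silyl ether [(1R,2S,4R,5R,6S)-1,2-bis(benzyloxy)-4-(tert-butyldimethylsilyloxy)-6-(dimethylphenylsilyl)-5-hydroxycyclohexyl]methyl benzoate
Conditions: TBSCl, imidazole, DMF, 0 °C
Reagents that add atoms: tert-butyldimethylsilyl chloride, CC(C)(C)[Si](C)(C)Cl
Why: Mono-silylation discriminates on steric grounds, since the C4 hydroxyl sits next to the C3 methylene whereas the C5 hydroxyl is shielded by the adjacent carbon bearing the dimethylphenylsilyl group.

Step 16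
Reactants: 25 silyl ether
Product: 26 dibenzoate [(1R,2S,4R,5R,6S)-5-(benzoyloxy)-1,2-bis(benzyloxy)-4-(tert-butyldimethylsilyloxy)-6-(dimethylphenylsilyl)cyclohexyl]methyl benzoate
Conditions: BzCl, DMAP, pyridine, 40 °C
Reagents that add atoms: benzoyl chloride, O=C(Cl)c1ccccc1
Why: DMAP-catalysed benzoylation of the remaining secondary hydroxyl gives the C5 benzoate under alkoxide-free conditions that avoid silyl migration and Peterson elimination.

Step 17
Reactants: 26 dibenzoate
Product: 27 alcohol [(1S,2S,4R,5S,6S)-5-(benzoyloxy)-1,2-bis(benzyloxy)-4-(tert-butyldimethylsilyloxy)-6-hydroxycyclohexyl]methyl benzoate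
Conditions: KBr, AcOOH, NaOAc, AcOH, 0 °C → rt
Reagents that add atoms: peracetic acid, CC(=O)OO
Why: In the one-pot Fleming–Tamao oxidation, electrophilic bromine from KBr and AcOOH removes the phenyl group from silicon by ipso substitution and peracetate then induces 1,2-migration of C6 from silicon to oxygen with retention, so the C6 hydroxyl appears cis to the C1 oxygen while esters, benzyl ethers and the TBS ether tolerate the buffered medium.

Step 18
Reactants: 27 alcohol
Product: 28 bis-silyl ether [(1R,2S,4R,5R,6S)-5-(benzoyloxy)-1,2-bis(benzyloxy)-4,6-bis(tert-butyldimethylsilyloxy)cyclohexyl]methyl benzoate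
Conditions: TBSOTf, 2,6-lutidine, CH2Cl2, 0 °C → rt
Reagents that add atoms: tert-butyldimethylsilyl triflate, CC(C)(C)[Si](C)(C)OS(=O)(=O)C(F)(F)F
Why: The hindered C6 hydroxyl is silylated by the highly electrophilic silyl triflate (silyl ether formation) so that only C2 can be oxidised later.

Step 19
Reactants: 28 bis-silyl ether
Product: 29 diol [(1R,2S,4R,5R,6S)-5-(benzoyloxy)-4,6-bis(tert-butyldimethylsilyloxy)-1,2-dihydroxycyclohexyl]methyl benzoate
Conditions: H2 (1 atm), Pd(OH)2/C, EtOAc, rt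
Reagents that add atoms: none
Why: Catalytic hydrogenolysis cleaves both benzyl ethers (secondary at C2, tertiary at C1) while benzoates and TBS ethers are inert in ethyl acetate.

Step 20
Reactants: 29 diol
Product: 30 ketone [(1S,4R,5R,6S)-5-(benzoyloxy)-4,6-bis(tert-butyldimethylsilyloxy)-1-hydroxy-2-oxocyclohexyl]methyl benzoate
Conditions: IBX, DMSO, rt
Reagents that add atoms: none
Why: IBX oxidises the secondary C2 alcohol to the ketone without cleaving the 1,2-diol, and the tertiary C1 hydroxyl cannot be oxidised.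

Step 21
Reactants: 30 ketone
Product: 31 target [(1S,4R,5R,6S)-5-(benzoyloxy)-1,4,6-trihydroxy-2-oxocyclohexyl]methyl benzoate
Conditions: HF·pyridine, THF, 0 °C → rt
Reagents that add atoms: none
Why: Acidic fluoride removes both TBS ethers (desilylation) under conditions that avoid base-induced benzoate migration, β-elimination of the C4 hydroxyl and α-ketol rearrangement.

**Compound list**

1 | ethyl 3,3-diethoxypropanoate | CCOC(=O)CC(OCC)OCC | starting material
2 | 3,3-diethoxy-N-methoxy-N-methylpropanamide | CCOC(OCC)CC(=O)N(C)OC | intermediate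
3 | ethynyl(dimethyl)phenylsilane | C#C[Si](C)(C)c1ccccc1 | starting material
4 | lithium [dimethyl(phenyl)silyl]acetylide | [Li]C#C[Si](C)(C)c1ccccc1 | intermediate
5 | 5,5-diethoxy-1-[dimethyl(phenyl)silyl]pent-1-yn-3-one | CCOC(OCC)CC(=O)C#C[Si](C)(C)c1ccccc1 | intermediate
6 | (3R)-5,5-diethoxy-1-[dimethyl(phenyl)silyl]pent-1-yn-3-ol | CCOC(OCC)C[C@@H](O)C#C[Si](C)(C)c1ccccc1 | intermediate
7 | tert-butyl{[(3R)-5,5-diethoxy-1-(dimethylphenylsilyl)pent-1-yn-3-yl]oxy}dimethylsilane | CCOC(OCC)C[C@@H](O[Si](C)(C)C(C)(C)C)C#C[Si](C)(C)c1ccccc1 | intermediate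
8 | (3R)-3-(tert-butyldimethylsilyloxy)-5-[dimethyl(phenyl)silyl]pent-4-ynal | O=CC[C@@H](O[Si](C)(C)C(C)(C)C)C#C[Si](C)(C)c1ccccc1 | intermediate
9 | (4R)-4-benzyl-1,3-oxazolidin-2-one | O=C1N[C@H](Cc2ccccc2)CO1 | starting material
10 | (benzyloxy)acetyl chloride | O=C(Cl)COCc1ccccc1 | starting material
11 | N-lithio-(4R)-4-benzyl-1,3-oxazolidin-2-one | [Li]N1[C@H](Cc2ccccc2)COC1=O | intermediate
12 | (4R)-4-benzyl-3-[(benzyloxy)acetyl]-1,3-oxazolidin-2-one | O=C(COCc1ccccc1)N1[C@H](Cc2ccccc2)COC1=O | intermediate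
13 | (Z)-dibutylboron enolate of 12 | CCCCB(CCCC)O/C(=C\OCc1ccccc1)N1[C@H](Cc2ccccc2)COC1=O | intermediate
14 | (4R)-4-benzyl-3-[(2R,3S,5R)-2-(benzyloxy)-5-(tert-butyldimethylsilyloxy)-7-(dimethylphenylsilyl)-3-hydroxyhept-6-ynoyl]-1,3-oxazolidin-2-one | O=C([C@H](OCc1ccccc1)[C@@H](O)C[C@@H](O[Si](C)(C)C(C)(C)C)C#C[Si](C)(C)c1ccccc1)N1[C@H](Cc2ccccc2)COC1=O | intermediate
15 | (4R)-4-benzyl-3-[(2R,3S,5R)-2-(benzyloxy)-7-(dimethylphenylsilyl)-3,5-dihydroxyhept-6-ynoyl]-1,3-oxazolidin-2-one | O=C([C@H](OCc1ccccc1)[C@@H](O)C[C@@H](O)C#C[Si](C)(C)c1ccccc1)N1[C@H](Cc2ccccc2)COC1=O | intermediate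
16 | (3R,4S,6R)-3-(benzyloxy)-6-[(dimethylphenylsilyl)ethynyl]-4-hydroxyoxan-2-one | O=C1O[C@@H](C#C[Si](C)(C)c2ccccc2)C[C@H](O)[C@H]1OCc1ccccc1 | intermediate
17 | (3R,4S,6R)-3,4-bis(benzyloxy)-6-[(dimethylphenylsilyl)ethynyl]oxan-2-one | O=C1O[C@@H](C#C[Si](C)(C)c2ccccc2)C[C@H](OCc2ccccc2)[C@H]1OCc1ccccc1 | intermediate
18 | (3R,4S,6R)-3,4-bis(benzyloxy)-6-[(Z)-2-(dimethylphenylsilyl)ethenyl]oxan-2-one | O=C1O[C@@H](/C=C\[Si](C)(C)c2ccccc2)C[C@H](OCc2ccccc2)[C@H]1OCc1ccccc1 | intermediate
19 | (2R,4S)-4,5-bis(benzyloxy)-2-[(Z)-2-(dimethylphenylsilyl)ethenyl]-6-(trimethylsilyloxy)-3,4-dihydro-2H-pyran | C[Si](C)(C)OC1=C(OCc2ccccc2)[C@@H](OCc2ccccc2)C[C@H](/C=C\[Si](C)(C)c2ccccc2)O1 | intermediate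
20 | trimethylsilyl (1S,2S,6S)-1,2-bis(benzyloxy)-6-(dimethylphenylsilyl)cyclohex-4-ene-1-carboxylate | C[Si](C)(C)OC(=O)[C@@]1(OCc2ccccc2)[C@@H](OCc2ccccc2)CC=C[C@@H]1[Si](C)(C)c1ccccc1 | intermediate
21 | (1S,2S,6S)-1,2-bis(benzyloxy)-6-(dimethylphenylsilyl)cyclohex-4-ene-1-carboxylic acid | OC(=O)[C@@]1(OCc2ccccc2)[C@@H](OCc2ccccc2)CC=C[C@@H]1[Si](C)(C)c1ccccc1 | intermediate
22 | [(1R,2S,6S)-1,2-bis(benzyloxy)-6-(dimethylphenylsilyl)cyclohex-4-en-1-yl]methanol | OC[C@@]1(OCc2ccccc2)[C@@H](OCc2ccccc2)CC=C[C@@H]1[Si](C)(C)c1ccccc1 | intermediate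
23 | [(1R,2S,6S)-1,2-bis(benzyloxy)-6-(dimethylphenylsilyl)cyclohex-4-en-1-yl]methyl benzoate | O=C(OC[C@@]1(OCc2ccccc2)[C@@H](OCc2ccccc2)CC=C[C@@H]1[Si](C)(C)c1ccccc1)c1ccccc1 | intermediate
24 | [(1R,2S,4R,5R,6S)-1,2-bis(benzyloxy)-6-(dimethylphenylsilyl)-4,5-dihydroxycyclohexyl]methyl benzoate | O=C(OC[C@@]1(OCc2ccccc2)[C@@H](OCc2ccccc2)C[C@@H](O)[C@@H](O)[C@@H]1[Si](C)(C)c1ccccc1)c1ccccc1 | intermediate
25 | [(1R,2S,4R,5R,6S)-1,2-bis(benzyloxy)-4-(tert-butyldimethylsilyloxy)-6-(dimethylphenylsilyl)-5-hydroxycyclohexyl]methyl benzoate | O=C(OC[C@@]1(OCc2ccccc2)[C@@H](OCc2ccccc2)C[C@@H](O[Si](C)(C)C(C)(C)C)[C@@H](O)[C@@H]1[Si](C)(C)c1ccccc1)c1ccccc1 | intermediate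
26 | [(1R,2S,4R,5R,6S)-5-(benzoyloxy)-1,2-bis(benzyloxy)-4-(tert-butyldimethylsilyloxy)-6-(dimethylphenylsilyl)cyclohexyl]methyl benzoate | O=C(OC[C@@]1(OCc2ccccc2)[C@@H](OCc2ccccc2)C[C@@H](O[Si](C)(C)C(C)(C)C)[C@@H](OC(=O)c2ccccc2)[C@@H]1[Si](C)(C)c1ccccc1)c1ccccc1 | intermediate
27 | [(1S,2S,4R,5S,6S)-5-(benzoyloxy)-1,2-bis(benzyloxy)-4-(tert-butyldimethylsilyloxy)-6-hydroxycyclohexyl]methyl benzoate | O=C(OC[C@@]1(OCc2ccccc2)[C@@H](OCc2ccccc2)C[C@@H](O[Si](C)(C)C(C)(C)C)[C@@H](OC(=O)c2ccccc2)[C@@H]1O)c1ccccc1 | intermediate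
28 | [(1R,2S,4R,5R,6S)-5-(benzoyloxy)-1,2-bis(benzyloxy)-4,6-bis(tert-butyldimethylsilyloxy)cyclohexyl]methyl benzoate | O=C(OC[C@@]1(OCc2ccccc2)[C@@H](OCc2ccccc2)C[C@@H](O[Si](C)(C)C(C)(C)C)[C@@H](OC(=O)c2ccccc2)[C@@H]1O[Si](C)(C)C(C)(C)C)c1ccccc1 | intermediate
29 | [(1R,2S,4R,5R,6S)-5-(benzoyloxy)-4,6-bis(tert-butyldimethylsilyloxy)-1,2-dihydroxycyclohexyl]methyl benzoate | O=C(OC[C@@]1(O)[C@@H](O)C[C@@H](O[Si](C)(C)C(C)(C)C)[C@@H](OC(=O)c2ccccc2)[C@@H]1O[Si](C)(C)C(C)(C)C)c1ccccc1 | intermediate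
30 | [(1S,4R,5R,6S)-5-(benzoyloxy)-4,6-bis(tert-butyldimethylsilyloxy)-1-hydroxy-2-oxocyclohexyl]methyl benzoate | O=C(OC[C@@]1(O)C(=O)C[C@@H](O[Si](C)(C)C(C)(C)C)[C@@H](OC(=O)c2ccccc2)[C@@H]1O[Si](C)(C)C(C)(C)C)c1ccccc1 | intermediate
31 | [(1S,4R,5R,6S)-5-(benzoyloxy)-1,4,6-trihydroxy-2-oxocyclohexyl]methyl benzoate (CNP0127041.1) | O=C(OC[C@@]1(O)C(=O)C[C@@H](O)[C@@H](OC(=O)c2ccccc2)[C@@H]1O)c1ccccc1 | target

**Step count and risks**

Total: 21 steps. Longest linear sequence: 20 steps (steps 1–5 and 7–21); step 6 is a one-step side branch.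

Steps most likely to fail:

1. Step 11. The lithium enolate may expel the C2 benzyloxy group by E1cB elimination before it is silylated, and the boat rearrangement may be slow because the Z-silyl group lies on the inside of the allyl unit. The fallback carries the C2 oxygen through the rearrangement as an oxide, which cannot leave. It sets out from 16: Lindlar semihydrogenation would give the (Z)-vinylsilane hydroxy lactone F1. Two equivalents of LiN(iPr)2 at −78 °C followed by TMSCl would give the bis-silylated ketene acetal F2, and heating in toluene would rearrange it to the silyl ester silyl ether F3. Aqueous work-up would give the C2-hydroxy acid F4, and NaH/BnBr in DMF would convert it into the benzyl ester dibenzyl ether F5. LiAlH4 reduction of F5 comes back to the route at 22.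

2. Step 17. Once silicon is activated, anti-elimination of silicon together with the neighbouring C5 benzoate (Peterson-type fragmentation) may compete with migration of C6 to oxygen, and ipso substitution at the hindered silane may be slow. The fallback oxidises silicon while C4–O and C5–O are tied up as a ketal, so no acyloxy leaving group flanks silicon. It sets out from 24: 2,2-dimethoxypropane/PPTS would give the acetonide F6, and the same KBr/AcOOH/NaOAc oxidation would give the C6 alcohol F7. TBSOTf/2,6-lutidine would give the C6 silyl ether F8, and aqueous AcOH would release the C4/C5 diol F9. TBSCl/imidazole would silylate C4 selectively to give the C5 alcohol F10, and BzCl/DMAP benzoylation of F10 comes back to the route at 28.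

3. Step 15. Site selectivity in the mono-silylation of the C4/C5 diol may be poor, or the silyl group may migrate, which would place the benzoate on the wrong oxygen. The fallback differentiates the two hydroxyls by lactonisation instead of sterics. It sets out from 21: OsO4/NMO would give the dihydroxy acid F11. EDC·HCl/DMAP would close the five-membered lactone between C7 and the C5 oxygen (the 6-oxabicyclo[3.2.1]octanone mode usual for cis-3-hydroxycyclohexanecarboxylic acids), giving the C4 alcohol F12. TBSCl/imidazole would then silylate the only free hydroxyl to give the lactone silyl ether F13, and LiAlH4 would open the lactone to the C7/C5 diol F14. Double benzoylation of F14 (BzCl, DMAP, pyridine) comes back to the route at 26.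

**Further compounds**

F1 | step 11 | (3R,4S,6R)-3-(benzyloxy)-6-[(Z)-2-(dimethylphenylsilyl)ethenyl]-4-hydroxyoxan-2-one | O=C1O[C@@H](/C=C\[Si](C)(C)c2ccccc2)C[C@H](O)[C@H]1OCc1ccccc1
F2 | step 11 | (2R,4S)-5-(benzyloxy)-2-[(Z)-2-(dimethylphenylsilyl)ethenyl]-4,6-bis(trimethylsilyloxy)-3,4-dihydro-2H-pyran | C[Si](C)(C)OC1=C(OCc2ccccc2)[C@@H](O[Si](C)(C)C)C[C@H](/C=C\[Si](C)(C)c2ccccc2)O1
F3 | step 11 | trimethylsilyl 1-(benzyloxy)-6-(dimethylphenylsilyl)-2-(trimethylsilyloxy)cyclohex-4-ene-1-carboxylate (plan locants, configuration as in 21) | C[Si](C)(C)OC(=O)[C@@]1(OCc2ccccc2)[C@@H](O[Si](C)(C)C)CC=C[C@@H]1[Si](C)(C)c1ccccc1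
F4 | step 11 | 1-(benzyloxy)-6-(dimethylphenylsilyl)-2-hydroxycyclohex-4-ene-1-carboxylic acid (plan locants, configuration as in 21) | OC(=O)[C@@]1(OCc2ccccc2)[C@@H](O)CC=C[C@@H]1[Si](C)(C)c1ccccc1
F5 | step 11 | benzyl 1,2-bis(benzyloxy)-6-(dimethylphenylsilyl)cyclohex-4-ene-1-carboxylate (plan locants, configuration as in 21) | O=C(OCc1ccccc1)[C@@]1(OCc2ccccc2)[C@@H](OCc2ccccc2)CC=C[C@@H]1[Si](C)(C)c1ccccc1
F6 | step 17 | C4,C5-O-isopropylidene derivative of diol 24 | O=C(OC[C@@]1(OCc2ccccc2)[C@@H](OCc2ccccc2)C[C@@H]2[C@@H](OC(C)(C)O2)[C@@H]1[Si](C)(C)c1ccccc1)c1ccccc1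
F7 | step 17 | C6 alcohol from F6 (silicon replaced by hydroxyl with retention) | O=C(OC[C@@]1(OCc2ccccc2)[C@@H](OCc2ccccc2)C[C@@H]2[C@@H](OC(C)(C)O2)[C@@H]1O)c1ccccc1
F8 | step 17 | C6 tert-butyldimethylsilyl ether of F7 | O=C(OC[C@@]1(OCc2ccccc2)[C@@H](OCc2ccccc2)C[C@@H]2[C@@H](OC(C)(C)O2)[C@@H]1O[Si](C)(C)C(C)(C)C)c1ccccc1
F9 | step 17 | C4,C5-diol with C6 silyl ether (acetonide removed from F8) | O=C(OC[C@@]1(OCc2ccccc2)[C@@H](OCc2ccccc2)C[C@@H](O)[C@@H](O)[C@@H]1O[Si](C)(C)C(C)(C)C)c1ccccc1
F10 | step 17 | C4,C6-bis(tert-butyldimethylsilyl) ether with free C5 hydroxyl | O=C(OC[C@@]1(OCc2ccccc2)[C@@H](OCc2ccccc2)C[C@@H](O[Si](C)(C)C(C)(C)C)[C@@H](O)[C@@H]1O[Si](C)(C)C(C)(C)C)c1ccccc1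
F11 | step 15 | 1,2-bis(benzyloxy)-6-(dimethylphenylsilyl)-4,5-dihydroxycyclohexane-1-carboxylic acid (plan locants, C4 and C5 hydroxyls anti to silicon) | OC(=O)[C@@]1(OCc2ccccc2)[C@@H](OCc2ccccc2)C[C@@H](O)[C@@H](O)[C@@H]1[Si](C)(C)c1ccccc1
F12 | step 15 | bridged lactone of F11 between C7 and the C5 oxygen, C4 hydroxyl free | O=C1O[C@@H]2[C@H](O)C[C@H](OCc3ccccc3)[C@@]1(OCc3ccccc3)[C@H]2[Si](C)(C)c1ccccc1
F13 | step 15 | C4 tert-butyldimethylsilyl ether of lactone F12 | O=C1O[C@@H]2[C@H](O[Si](C)(C)C(C)(C)C)C[C@H](OCc3ccccc3)[C@@]1(OCc3ccccc3)[C@H]2[Si](C)(C)c1ccccc1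
F14 | step 15 | C7,C5-diol with C4 silyl ether (lactone F13 reduced) | OC[C@@]1(OCc2ccccc2)[C@@H](OCc2ccccc2)C[C@@H](O[Si](C)(C)C(C)(C)C)[C@@H](O)[C@@H]1[Si](C)(C)c1ccccc1
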